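**Assumptions:** the SMILES encodes the (2R,3R)-2,3-trans dihydroflavonol, and that is the isomer planned for. MOMCl, bases, poly-L-leucine and solvents are treated as reagents; "prenyl" means 3-methylbut-2-en-1-yl.

## Retrosynthetic overview
1. The pyranone C ring is the only ring formed, and it is formed last: the 2'-phenol opens a (αR,βS)-chalcone epoxide 6-endo at the benzylic carbon (O1–C2 bond), with MOM removal in the same pot.
2. The epoxide comes from an (E)-chalcone by poly-L-leucine (Juliá–Colonna) nucleophilic epoxidation, which attacks only the enone and leaves both prenyl alkenes alone.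
3. The chalcone is cut at Cα=Cβ into a C13 A-ring acetophenone and a C12 B-ring benzaldehyde, joined by Claisen–Schmidt condensation.
4. The A-ring ketone comes from resorcinol by two successive directed ortho-metalations (prenyl bromide, then a Weinreb acetamide).
5. The B-ring aldehyde comes from 4-bromophenol by ortho C-prenylation, MOM protection and Br/Li exchange–formylation.

## Route

**Fragment A (A-ring ketone)**

**Step 1**
Reactants: 1, resorcinol
Product: 2, 1,3-bis(methoxymethoxy)benzene
Conditions: NaH, MOMCl, DMF, 0 °C → rt
Reagents that add atoms: chloromethyl methyl ether (MOMCl), COCCl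
Why: Williamson-type O-alkylation protects both phenols as base-stable MOM acetals that also serve as ortho-directing groups for the next two steps.

**Step 2**
Reactants: 2, 1,3-bis(methoxymethoxy)benzene; 3, prenyl bromide
Product: 4, 1,3-bis(methoxymethoxy)-2-prenylbenzene
Conditions: n-BuLi, THF, 0 °C → rt; CuI (0.5 equiv), −40 °C; then 3, −40 °C → rt
Reagents that add atoms: prenyl bromide (3), CC(C)=CCBr
Why: Directed ortho-metalation occurs at C2 between the two OMOM groups, and the aryl copper/lithium species is allylated by SN2 to give the linear prenyl group.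

**Step 3**
Reactants: 4, 1,3-bis(methoxymethoxy)-2-prenylbenzene; 5, N-methoxy-N-methylacetamide
Product: 6, 1-[2,4-bis(methoxymethoxy)-3-prenylphenyl]ethan-1-one
Conditions: s-BuLi, TMEDA, THF, −78 °C, 1 h; then 5, −78 → 0 °C; aq NH4Cl
Reagents that add atoms: N-methoxy-N-methylacetamide (5), CON(C)C(C)=O
Why: With C2 blocked, a second directed ortho-metalation occurs at C4 (kinetic ring lithiation ortho to OMOM at low temperature), and Weinreb amide acylation stops cleanly at the methyl ketone.

**Fragment B (B-ring aldehyde)**

**Step 4**
Reactants: 7, 4-bromophenol; 3, prenyl bromide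
Product: 8, 4-bromo-2-prenylphenol
Conditions: NaH (1.0 equiv), toluene, 0 °C → rt; then 3, rt, 16 h
Reagents that add atoms: prenyl bromide (3), CC(C)=CCBr
Why: In a non-polar solvent the tightly ion-paired sodium phenoxide undergoes C-alkylation at the ortho position (para is blocked by Br) by SN2 on the primary allylic bromide.

**Step 5**
Reactants: 8, 4-bromo-2-prenylphenol
Product: 9, 4-bromo-1-(methoxymethoxy)-2-prenylbenzene
Conditions: MOMCl, i-Pr2NEt, CH2Cl2, 0 °C → rt
Reagents that add atoms: chloromethyl methyl ether (MOMCl), COCCl
Why: MOM protection masks the acidic phenol before organolithium chemistry and gives the same protecting group as fragment A, so one final deprotection suffices.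

**Step 6**
Reactants: 9, 4-bromo-1-(methoxymethoxy)-2-prenylbenzene; 10, N,N-dimethylformamide
Product: 11, 4-(methoxymethoxy)-3-prenylbenzaldehyde
Conditions: n-BuLi, THF, −78 °C, 20 min; then 10, −78 → 0 °C; aq NH4Cl
Reagents that add atoms: DMF (10), CN(C)C=O
Why: Br/Li exchange at −78 °C is faster than any deprotonation, and trapping the aryllithium with DMF (Bouveault formylation) gives the aldehyde para to the oxygen.

**Fragment union and endgame**

**Step 7**
Reactants: 6, A-ring ketone; 11, B-ring aldehyde
Product: 12, (E)-1-[2,4-bis(methoxymethoxy)-3-prenylphenyl]-3-[4-(methoxymethoxy)-3-prenylphenyl]prop-2-en-1-one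
Conditions: KOH (50% aq, excess), EtOH, rt, 24–36 h
Reagents that add atoms: none
Why: Claisen–Schmidt aldol condensation of a methyl ketone with a non-enolisable aldehyde, followed by E1cB dehydration, gives the (E)-enone; MOM ethers and prenyl groups are inert to hydroxide, and the protected 2'-oxygen cannot cyclise to a flavanone.

**Step 8**
Reactants: 12, (E)-chalcone
Product: 13, [(2R,3S)-3-[4-(methoxymethoxy)-3-prenylphenyl]oxiran-2-yl][2,4-bis(methoxymethoxy)-3-prenylphenyl]methanone (trans epoxide, αR,βS)
Conditions: poly-L-leucine, urea·H2O2, DBU, THF, rt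
Reagents that add atoms: hydrogen peroxide (as the urea adduct), OO
Why: Juliá–Colonna asymmetric Weitz–Scheffer epoxidation, in which hydroperoxide adds conjugately only to the electron-poor enone and the L-polypeptide helix directs it to the face that gives the trans-(αR,βS) epoxide, setting both stereocentres.

**Step 9**
Reactants: 13, (αR,βS)-epoxide
Product: 14, 3-hydroxyglabrol, (2R,3R)-3,7-dihydroxy-2-(4-hydroxy-3-prenylphenyl)-8-prenyl-2,3-dihydro-4H-chromen-4-one
Conditions: 3 M aq HCl/MeOH (1:5), 40–45 °C, 1–2 h, stopped as soon as the MOM groups are gone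
Reagents that add atoms: none
Why: Acidic acetal cleavage frees the three phenols, and the 2'-OH opens the protonated epoxide 6-endo at the benzylic carbon with inversion (βS → 2R) while Cα is untouched (αR → 3R), giving the 2,3-trans diequatorial product, which is also the thermodynamic isomer.

## Compound list
1 | resorcinol | Oc1cccc(O)c1 | starting material
2 | 1,3-bis(methoxymethoxy)benzene | COCOc1cccc(OCOC)c1 | intermediate
3 | prenyl bromide (1-bromo-3-methylbut-2-ene) | CC(C)=CCBr | starting material
4 | 1,3-bis(methoxymethoxy)-2-prenylbenzene | COCOc1cccc(OCOC)c1CC=C(C)C | intermediate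
5 | N-methoxy-N-methylacetamide | CON(C)C(C)=O | starting material
6 | 1-[2,4-bis(methoxymethoxy)-3-prenylphenyl]ethan-1-one | CC(=O)c1ccc(OCOC)c(CC=C(C)C)c1OCOC | intermediate
7 | 4-bromophenol | Oc1ccc(Br)cc1 | starting material
8 | 4-bromo-2-prenylphenol | CC(C)=CCc1cc(Br)ccc1O | intermediate
9 | 4-bromo-1-(methoxymethoxy)-2-prenylbenzene | COCOc1ccc(Br)cc1CC=C(C)C | intermediate
10 | N,N-dimethylformamide | CN(C)C=O | starting material
11 | 4-(methoxymethoxy)-3-prenylbenzaldehyde | COCOc1ccc(C=O)cc1CC=C(C)C | intermediate
12 | (E)-1-[2,4-bis(methoxymethoxy)-3-prenylphenyl]-3-[4-(methoxymethoxy)-3-prenylphenyl]prop-2-en-1-one | COCOc1ccc(C(=O)/C=C/c2ccc(OCOC)c(CC=C(C)C)c2)c(OCOC)c1CC=C(C)C | intermediate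
13 | [(2R,3S)-3-[4-(methoxymethoxy)-3-prenylphenyl]oxiran-2-yl][2,4-bis(methoxymethoxy)-3-prenylphenyl]methanone | COCOc1ccc(C(=O)[C@@H]2O[C@H]2c3ccc(OCOC)c(CC=C(C)C)c3)c(OCOC)c1CC=C(C)C | intermediate
14 | 3-hydroxyglabrol, (2R,3R) | CC(C)=CCc1cc([C@H]2Oc3c(ccc(O)c3CC=C(C)C)C(=O)[C@@H]2O)ccc1O | target

## Summary
**Total steps:** 9

**Longest linear sequence:** 6 steps (1 → 2 → 3 → 7 → 8 → 9; the B-ring branch 4 → 5 → 6 → 7 → 8 → 9 is also 6), i.e. 6/9 of the total.

**Steps most likely to fail, with fallbacks**

1. **Step 9 (acidic MOM removal and cyclisation).** Risks are acid-promoted cyclisation of an ortho-prenyl phenol to a 2,2-dimethylchroman, 5-exo closure to an aurone-type product, or aryl migration. Fallback: separate ring closure from deprotection. Open the epoxide at Cβ with BnSH/SnCl4 at −20 °C, which also cleaves the 2'-MOM, then close the ring by AgBF4-promoted displacement of the benzylic thioether by the 2'-OH. The two remaining MOM groups are then removed under mild conditions (PPTS, warm t-BuOH).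

2. **Step 8 (Juliá–Colonna epoxidation of a hindered 2'-alkoxy chalcone).** The reaction may be slow or give low ee. Fallback: make the racemic trans epoxide with H2O2/NaOH, carry it through step 9, and resolve the racemic trans-dihydroflavonol at the end by lipase-mediated kinetic acylation of the 3-OH or by preparative chiral chromatography.

3. **Step 3 (second ortho-lithiation next to a prenyl group).** Competing deprotonation of the benzylic/allylic CH2 would erode the yield. Fallback: install the acetyl group before the prenyl group. Acylate resorcinol with AcOH/BF3·OEt2 to 2,4-dihydroxyacetophenone, iodinate at C3 (I2/HIO3), protect as the bis-MOM ether, and introduce the prenyl group by Stille coupling with tributyl(prenyl)stannane, so that no organolithium meets a prenylated arene.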